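**Plan**

Atom names used below: furanone ring O1, C2 (lactone C=O), C3 (C-methyl), C4 (C-OH), C5; side chain C1' (exocyclic =CH) to C13' (CH2 on the furan).

1. Retrosynthesis: the furanone is opened at C4–C5, which at the same time unties O1 from C2 and leads back to a C14 aldehyde (its CHO carbon is C5), triphenylphosphine and a methylmalonyl thioester chloride. The chain is then cut at C12'–C13' (furylmethyl Grignard reagent + tosylate) and at C4'–C5' (alkyl Grignard reagent + allylic chloride).
2. Forward: (R)-linalool gives the C5'–C12' allylic chloride; copper-catalysed coupling adds the C1'–C4' unit; hydroboration, tosylation and furylmethyl coupling complete the chain; oxidation, phosphonium salt formation and ring closure build the furanone last; desilylation ends the route.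
3. Stereochemistry: C10' comes from (R)-linalool (the descriptor becomes S only through a CIP priority change), C2' from methyl hydrogen (R)-3-methylglutarate, 6'E from the SeO2 oxidation, and 5Z is the thermodynamic geometry set in the key step.
4. Enabling feature: C5 is an enol-ester carbon (bonded to ring O1, to C4 and doubly to C1'), so the ring is the enol lactone of a 1,2-diketone. C5 can therefore be an aldehyde carbon that is made nucleophilic by O-acylation plus a phosphonio group, attacks the C4 acyl carbon, and then loses the phosphine to leave C5=C1'.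

Key step: step 17

**Route**

Step 1
Reactants: 1 (R)-linalool
Product: 2 {[(3R)-3,7-dimethylocta-1,6-dien-3-yl]oxy}triethylsilane
Conditions: Et3SiOTf, 2,6-lutidine, CH2Cl2, −78 °C
Reagents that add atoms: triethylsilyl trifluoromethanesulfonate, CC[Si](CC)(CC)OS(=O)(=O)C(F)(F)F
Why: Silylation of the hindered tertiary alcohol with a silyl triflate; the stereocentre is not involved.

Step 2
Reactants: 2 {[(3R)-3,7-dimethylocta-1,6-dien-3-yl]oxy}triethylsilane
Product: 3 (2E,6R)-2,6-dimethyl-6-(triethylsilyloxy)octa-2,7-dien-1-ol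
Conditions: SeO2 (cat.), t-BuOOH, salicylic acid (cat.), CH2Cl2, rt
Reagents that add atoms: tert-butyl hydroperoxide, CC(C)(C)OO
Why: Sharpless SeO2/t-BuOOH allylic oxidation (ene reaction, then [2,3]-shift) should hydroxylate the (E)-methyl group of the trisubstituted alkene, since the vinyl group has no allylic hydrogen.

Step 3
Reactants: 3 (2E,6R)-2,6-dimethyl-6-(triethylsilyloxy)octa-2,7-dien-1-ol
Product: 4 {[(3R,6E)-8-chloro-3,7-dimethylocta-1,6-dien-3-yl]oxy}triethylsilane
Conditions: N-chlorosuccinimide, Me2S, CH2Cl2, −20 → 0 °C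
Reagents that add atoms: N-chlorosuccinimide, ClN1C(=O)CCC1=O
Why: Corey–Kim chlorination (alkoxysulfonium ion, SN2 by chloride) converts the primary allylic alcohol without allylic transposition, so the (E) geometry is kept.

Step 4
Reactants: 5 methyl hydrogen (R)-3-methylglutarate
Product: 6 methyl (3R)-5-hydroxy-3-methylpentanoate
Conditions: BH3·SMe2, THF, 0 °C → rt; MeOH
Reagents that add atoms: none
Why: Borane reduces the carboxylic acid much faster than the ester, which tells the two ends apart; the stereocentre is β to both carbonyls and is not touched.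

Step 5
Reactants: 6 methyl (3R)-5-hydroxy-3-methylpentanoate
Product: 7 methyl (3R)-3-methyl-5-(triethylsilyloxy)pentanoate
Conditions: Et3SiCl, imidazole, CH2Cl2, 0 °C
Reagents that add atoms: chlorotriethylsilane, CC[Si](Cl)(CC)CC
Why: Standard silylation of a primary alcohol, done at once to forestall lactonisation.

Step 6
Reactants: 7 methyl (3R)-3-methyl-5-(triethylsilyloxy)pentanoate
Product: 8 (3S)-3-methyl-5-(triethylsilyloxy)pentan-1-ol
Conditions: i-Bu2AlH, CH2Cl2, −78 → 0 °C; aq. potassium sodium tartrate (KNaC4H4O6)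
Reagents that add atoms: none
Why: Ester reduction with i-Bu2AlH to the primary alcohol; the descriptor changes only through CIP priorities.

Step 7
Reactants: 8 (3S)-3-methyl-5-(triethylsilyloxy)pentan-1-ol
Product: 10 {[(3R)-5-bromo-3-methylpentyl]oxy}triethylsilane, via mesylate 9 (not isolated)
Conditions: MsCl, Et3N, CH2Cl2, 0 °C; then LiBr, acetone, 45 °C
Reagents that add atoms: lithium bromide, [Li+].[Br-]
Why: Mesylation followed by SN2 displacement with bromide is a non-acidic way to the bromide that spares the silyl ether.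

Step 8
Reactants: 10 {[(3R)-5-bromo-3-methylpentyl]oxy}triethylsilane; 4 {[(3R,6E)-8-chloro-3,7-dimethylocta-1,6-dien-3-yl]oxy}triethylsilane
Product: 12 (3S,7E,11R)-3,7,11-trimethyl-1,11-bis(triethylsilyloxy)trideca-7,12-diene, via Grignard reagent 11 (not isolated)
Conditions: 10, Mg, THF, 45 °C; then 4, Li2CuCl4 (3 mol %), THF, −78 → 0 °C
Reagents that add atoms: none
Why: Copper-catalysed Grignard–allylic halide coupling (Kochi–Schlosser type) should substitute at the primary allylic carbon and not at the more hindered γ carbon, so the (E)-trisubstituted alkene is kept.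

Step 9
Reactants: 12 (3S,7E,11R)-3,7,11-trimethyl-1,11-bis(triethylsilyloxy)trideca-7,12-diene
Product: 13 (3R,6E,11S)-3,7,11-trimethyl-3,13-bis(triethylsilyloxy)tridec-6-en-1-ol
Conditions: 9-BBN, THF, 0 → 45 °C; then NaOH, H2O2, H2O, 0 °C
Reagents that add atoms: hydrogen peroxide, OO
Why: Anti-Markovnikov hydroboration–oxidation with 9-BBN should touch only the monosubstituted alkene, the trisubstituted one being too hindered.

Step 10
Reactants: 13 (3R,6E,11S)-3,7,11-trimethyl-3,13-bis(triethylsilyloxy)tridec-6-en-1-ol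
Product: 14 (3R,6E,11S)-3,7,11-trimethyl-3,13-bis(triethylsilyloxy)tridec-6-en-1-yl 4-methylbenzenesulfonate
Conditions: TsCl, pyridine, DMAP (cat.), CH2Cl2, 0 °C
Reagents that add atoms: 4-toluenesulfonyl chloride, Cc1ccc(cc1)S(Cl)(=O)=O
Why: Tosylation of the primary alcohol.

Step 11
Reactants: 15 furan-3-ylmethanol
Product: 16 3-(chloromethyl)furan
Conditions: SOCl2, pyridine, Et2O, 0 °C; used at once as a solution
Reagents that add atoms: thionyl chloride, ClS(Cl)=O
Why: Chlorination of the furylmethyl alcohol via its chlorosulfite, with pyridine buffering the acid-sensitive furan.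

Step 12
Reactants: 16 3-(chloromethyl)furan; 14 (3R,6E,11S)-3,7,11-trimethyl-3,13-bis(triethylsilyloxy)tridec-6-en-1-yl 4-methylbenzenesulfonate
Product: 18 3-[(4S,7E,12S)-4,8,12-trimethyl-4,14-bis(triethylsilyloxy)tetradec-7-en-1-yl]furan, via furylmethyl Grignard reagent 17 (not isolated)
Conditions: 16, Mg, THF, 0 °C; then 14, Li2CuCl4 (5 mol %), THF, −78 → 0 °C
Reagents that add atoms: none
Why: Copper-catalysed coupling of a furan-3-ylmethyl Grignard reagent with a primary sulfonate, the usual way to attach 3-furylmethyl units to terpenoid chains.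

Step 13
Reactants: 18 3-[(4S,7E,12S)-4,8,12-trimethyl-4,14-bis(triethylsilyloxy)tetradec-7-en-1-yl]furan
Product: 19 (3S,7E,11S)-14-(furan-3-yl)-3,7,11-trimethyl-11-(triethylsilyloxy)tetradec-7-enal
Conditions: (COCl)2, DMSO, CH2Cl2, −78 → −30 °C; then Et3N, −78 → 0 °C
Reagents that add atoms: none
Why: Swern conditions are known to cleave a primary triethylsilyl ether in situ and oxidise it to the aldehyde while the hindered tertiary silyl ether survives; the stereocentre is β to the new carbonyl and cannot epimerise.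

Step 14
Reactants: 20 2,2,5-trimethyl-1,3-dioxane-4,6-dione
Product: 21 2-methyl-3-oxo-3-(phenylsulfanyl)propanoic acid
Conditions: PhSH, toluene, 100 °C
Reagents that add atoms: benzenethiol, Sc1ccccc1
Why: Ring opening of the Meldrum's acid derivative by the thiol with loss of acetone, the usual synthesis of malonic acid half thioesters.

Step 15
Reactants: 21 2-methyl-3-oxo-3-(phenylsulfanyl)propanoic acid
Product: 22 S-phenyl 3-chloro-2-methyl-3-oxopropanethioate
Conditions: (COCl)2, DMF (cat.), CH2Cl2, 0 °C → rt; used crude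
Reagents that add atoms: oxalyl chloride, ClC(=O)C(Cl)=O
Why: Acid chloride formation under Vilsmeier catalysis.

Step 16
Reactants: 19 (3S,7E,11S)-14-(furan-3-yl)-3,7,11-trimethyl-11-(triethylsilyloxy)tetradec-7-enal; 22 S-phenyl 3-chloro-2-methyl-3-oxopropanethioate
Product: 23 [(3S,7E,11S)-14-(furan-3-yl)-3,7,11-trimethyl-1-{[2-methyl-3-oxo-3-(phenylsulfanyl)propanoyl]oxy}-11-(triethylsilyloxy)tetradec-7-en-1-yl]triphenylphosphonium chloride
Conditions: PPh3, CH2Cl2, −20 °C → rt
Reagents that add atoms: triphenylphosphine, c1ccc(cc1)P(c1ccccc1)c1ccccc1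
Why: Triphenylphosphine adds reversibly to the aldehyde carbonyl and the alkoxide is trapped by O-acylation, giving a 1-(acyloxy)alkylphosphonium salt (Anders-type three-component salt formation); the P-bearing carbon and the malonyl carbon form as mixtures, and both become sp2 in the next step.

Step 17
Reactants: 23 [(3S,7E,11S)-14-(furan-3-yl)-3,7,11-trimethyl-1-{[2-methyl-3-oxo-3-(phenylsulfanyl)propanoyl]oxy}-11-(triethylsilyloxy)tetradec-7-en-1-yl]triphenylphosphonium chloride
Product: 26 (5Z)-5-[(2S,6E,10S)-13-(furan-3-yl)-2,6,10-trimethyl-10-(triethylsilyloxy)tridec-6-en-1-ylidene]-4-hydroxy-3-methylfuran-2(5H)-one, via ketene ylide 24 (not isolated), via phosphonio tetronate betaine 25 (not isolated)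
Conditions: NaN(SiMe3)2 (2.2 equiv), THF (0.01 M), −78 °C → rt; aq. NaH2PO4
Reagents that add atoms: none
Why: Proposed new method: the first equivalent of base removes the acidic C–H between the thioester and ester carbonyls and the enolate expels thiophenolate (E1cB) to give acylketene 24, while the second equivalent deprotonates the carbon that carries both the acyloxy oxygen O1 and the phosphonio group, so that the former aldehyde carbon becomes a carbanion (ylide). This ylide carbon adds to the ketene carbon in a 5-exo-dig closure (the C=O is exocyclic to the new ring), which forms the C4–C5 bond of the furanone and gives betaine 25; a Wittig collapse of 25 is not possible because it would put cumulated double bonds into the five-membered ring, so triphenylphosphine leaves C5 together with a proton of the neighbouring CH2 (base-assisted β-elimination) and the exocyclic C5=C1' double bond appears. The closest known reaction types are the C-acylation of phosphonium ylides by ketenes, thioesters and acid chlorides, the Wittig chemistry of 1-(acyloxy)alkylidenephosphoranes, and phosphine-mediated furan syntheses that run through O-acylated phosphonium ylides. No new stereocentre is formed and the (S)-CH(CH3) carbon next to the new double bond is never acidic, so it should be carried through unchanged; the (Z) geometry is the thermodynamic one (branched carbon syn to O1, away from the C4 oxygen) and can be reached by reversible conjugate addition of the liberated phosphine or thiolate at C1'. The step needs attack of the ylide carbon on the remote ketene carbon and not on its own ester carbonyl; a five-membered against a three-membered transition state secures this, and the 1,2-acyl shift would in any case lead, after loss of phosphine and enol lactonisation, to the same furanone.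

Step 18
Reactants: 26 (5Z)-5-[(2S,6E,10S)-13-(furan-3-yl)-2,6,10-trimethyl-10-(triethylsilyloxy)tridec-6-en-1-ylidene]-4-hydroxy-3-methylfuran-2(5H)-one
Product: 27 (5Z)-5-[(2S,6E,10S)-13-(furan-3-yl)-10-hydroxy-2,6,10-trimethyltridec-6-en-1-ylidene]-4-hydroxy-3-methylfuran-2(5H)-one
Conditions: HF·pyridine, pyridine, THF, 0 °C → rt
Reagents that add atoms: none
Why: Fluoride-mediated cleavage of the tertiary triethylsilyl ether under buffered conditions that the tetronic acid, the furan and both alkenes should tolerate.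

**Compound list**

1 | (R)-linalool, (3R)-3,7-dimethylocta-1,6-dien-3-ol | CC(C)=CCC[C@@](C)(O)C=C | starting material
2 | {[(3R)-3,7-dimethylocta-1,6-dien-3-yl]oxy}triethylsilane | CC(C)=CCC[C@@](C)(O[Si](CC)(CC)CC)C=C | intermediate
3 | (2E,6R)-2,6-dimethyl-6-(triethylsilyloxy)octa-2,7-dien-1-ol | OC/C(C)=C/CC[C@@](C)(O[Si](CC)(CC)CC)C=C | intermediate
4 | {[(3R,6E)-8-chloro-3,7-dimethylocta-1,6-dien-3-yl]oxy}triethylsilane | ClC/C(C)=C/CC[C@@](C)(O[Si](CC)(CC)CC)C=C | intermediate
5 | methyl hydrogen (R)-3-methylglutarate, (3R)-5-methoxy-3-methyl-5-oxopentanoic acid | OC(=O)C[C@@H](C)CC(=O)OC | starting material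
6 | methyl (3R)-5-hydroxy-3-methylpentanoate | OCC[C@@H](C)CC(=O)OC | intermediate
7 | methyl (3R)-3-methyl-5-(triethylsilyloxy)pentanoate | CC[Si](CC)(CC)OCC[C@@H](C)CC(=O)OC | intermediate
8 | (3S)-3-methyl-5-(triethylsilyloxy)pentan-1-ol | CC[Si](CC)(CC)OCC[C@@H](C)CCO | intermediate
9 | (3R)-3-methyl-5-(triethylsilyloxy)pentyl methanesulfonate (not isolated) | CC[Si](CC)(CC)OCC[C@@H](C)CCOS(C)(=O)=O | intermediate
10 | {[(3R)-5-bromo-3-methylpentyl]oxy}triethylsilane | CC[Si](CC)(CC)OCC[C@@H](C)CCBr | intermediate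
11 | [(3R)-3-methyl-5-(triethylsilyloxy)pentyl]magnesium bromide (not isolated) | CC[Si](CC)(CC)OCC[C@@H](C)CC[Mg]Br | intermediate
12 | (3S,7E,11R)-3,7,11-trimethyl-1,11-bis(triethylsilyloxy)trideca-7,12-diene | CC[Si](CC)(CC)OCC[C@@H](C)CCC/C(C)=C/CC[C@@](C)(O[Si](CC)(CC)CC)C=C | intermediate
13 | (3R,6E,11S)-3,7,11-trimethyl-3,13-bis(triethylsilyloxy)tridec-6-en-1-ol | CC[Si](CC)(CC)OCC[C@@H](C)CCC/C(C)=C/CC[C@@](C)(O[Si](CC)(CC)CC)CCO | intermediate
14 | (3R,6E,11S)-3,7,11-trimethyl-3,13-bis(triethylsilyloxy)tridec-6-en-1-yl 4-methylbenzenesulfonate | CC[Si](CC)(CC)OCC[C@@H](C)CCC/C(C)=C/CC[C@@](C)(O[Si](CC)(CC)CC)CCOS(=O)(=O)c1ccc(C)cc1 | intermediate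
15 | furan-3-ylmethanol | OCc1ccoc1 | starting material
16 | 3-(chloromethyl)furan | ClCc1ccoc1 | intermediate
17 | (furan-3-ylmethyl)magnesium chloride (not isolated) | Cl[Mg]Cc1ccoc1 | intermediate
18 | 3-[(4S,7E,12S)-4,8,12-trimethyl-4,14-bis(triethylsilyloxy)tetradec-7-en-1-yl]furan | CC[Si](CC)(CC)OCC[C@@H](C)CCC/C(C)=C/CC[C@@](C)(O[Si](CC)(CC)CC)CCCc1ccoc1 | intermediate
19 | (3S,7E,11S)-14-(furan-3-yl)-3,7,11-trimethyl-11-(triethylsilyloxy)tetradec-7-enal | O=CC[C@@H](C)CCC/C(C)=C/CC[C@@](C)(O[Si](CC)(CC)CC)CCCc1ccoc1 | intermediate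
20 | 2,2,5-trimethyl-1,3-dioxane-4,6-dione | CC1C(=O)OC(C)(C)OC1=O | starting material
21 | 2-methyl-3-oxo-3-(phenylsulfanyl)propanoic acid (racemic) | CC(C(=O)O)C(=O)Sc1ccccc1 | intermediate
22 | S-phenyl 3-chloro-2-methyl-3-oxopropanethioate (racemic) | CC(C(=O)Cl)C(=O)Sc1ccccc1 | intermediate
23 | [(3S,7E,11S)-14-(furan-3-yl)-3,7,11-trimethyl-1-{[2-methyl-3-oxo-3-(phenylsulfanyl)propanoyl]oxy}-11-(triethylsilyloxy)tetradec-7-en-1-yl]triphenylphosphonium chloride (mixture at C1 and at the malonyl carbon) | CC(C(=O)Sc1ccccc1)C(=O)OC(C[C@@H](C)CCC/C(C)=C/CC[C@@](C)(O[Si](CC)(CC)CC)CCCc1ccoc1)[P+](c1ccccc1)(c1ccccc1)c1ccccc1.[Cl-] | intermediate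
24 | ketene ylide, {(3S,7E,11S)-14-(furan-3-yl)-3,7,11-trimethyl-1-[(2-methyl-3-oxoprop-2-enoyl)oxy]-11-(triethylsilyloxy)tetradec-7-en-1-ylidene}triphenyl-λ5-phosphane (not isolated) | CC(=C=O)C(=O)OC(C[C@@H](C)CCC/C(C)=C/CC[C@@](C)(O[Si](CC)(CC)CC)CCCc1ccoc1)=P(c1ccccc1)(c1ccccc1)c1ccccc1 | intermediate
25 | phosphonio tetronate betaine, 5-[(2S,6E,10S)-13-(furan-3-yl)-2,6,10-trimethyl-10-(triethylsilyloxy)tridec-6-en-1-yl]-3-methyl-2-oxo-5-(triphenylphosphaniumyl)-2,5-dihydrofuran-4-olate (not isolated) | CC1=C([O-])C(C[C@@H](C)CCC/C(C)=C/CC[C@@](C)(O[Si](CC)(CC)CC)CCCc2ccoc2)([P+](c2ccccc2)(c2ccccc2)c2ccccc2)OC1=O | intermediate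
26 | (5Z)-5-[(2S,6E,10S)-13-(furan-3-yl)-2,6,10-trimethyl-10-(triethylsilyloxy)tridec-6-en-1-ylidene]-4-hydroxy-3-methylfuran-2(5H)-one | CC1=C(O)/C(=C/[C@@H](C)CCC/C(C)=C/CC[C@@](C)(O[Si](CC)(CC)CC)CCCc2ccoc2)OC1=O | intermediate
27 | (5Z)-5-[(2S,6E,10S)-13-(furan-3-yl)-10-hydroxy-2,6,10-trimethyltridec-6-en-1-ylidene]-4-hydroxy-3-methylfuran-2(5H)-one | CC1=C(O)/C(=C/[C@@H](C)CCC/C(C)=C/CC[C@@](C)(O)CCCc2ccoc2)OC1=O | target

**Totals and risks**

Total step count: 18. Longest linear sequence: 12 steps (from 5: steps 4, 5, 6, 7, 8, 9, 10, 12, 13, 16, 17, 18).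

Steps most likely to fail:

1. Step 17. The ylide may fragment or undergo non-productive acyl transfer before it finds the ketene, the ketene may oligomerise, or the betaine may not release the phosphine cleanly, giving poor conversion or E/Z mixtures. The fallback uses known chemistry, sets out from 19 and comes back at 26. Methyl (E)-3-methoxy-2-methylprop-2-enoate would be lithiated at C3 with LiN(i-Pr)2 (THF, −90 °C) and added to 19. The alkoxide should lactonise on warming to 4-methoxy-3-methyl-5-[(2S,6E,10S)-13-(furan-3-yl)-2,6,10-trimethyl-10-(triethylsilyloxy)tridec-6-en-1-yl]furan-2(5H)-one F1 (the tetronate annulation of β-lithiated β-methoxyacrylates). Deprotonation at C5 (LiN(i-Pr)2, THF, −78 °C) and PhSeBr would give the 5-(phenylselanyl) tetronate F2. H2O2/pyridine (CH2Cl2, 0 °C) would then form the selenoxide, whose syn-elimination can only run towards the side-chain CH2 and should give the O-methyl ylidene tetronate F3, the (Z) isomer being the more stable one. O-Demethylation with LiSPr in DMF would return to 26.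

2. Step 16. The phosphine–aldehyde addition is reversible and may not be captured by the acid chloride, and competing acylphosphonium formation or aldehyde self-condensation may consume material. The fallback sets out from 19 and comes back at 23. Acid chloride 22 with a catalytic amount of ZnCl2 (CH2Cl2, −20 °C) would add across the aldehyde to give the 1-chloroalkyl ester F4, and triphenylphosphine (MeCN, 40 °C) would then displace chloride to give 23.

3. Step 8. The cuprate may attack the γ carbon of the allylic chloride (allylic transposition with loss of the E-trisubstituted alkene), or the Grignard reagent may homocouple. The fallback sets out from 4 and comes back at 12. PhSO2Na (DMF, rt) would give {[(3R,6E)-3,7-dimethyl-8-(phenylsulfonyl)octa-1,6-dien-3-yl]oxy}triethylsilane F5. Deprotonation with n-BuLi (THF, −78 °C) and alkylation with bromide 10 would give the alkylated sulfone F6. Reductive desulfonylation with LiBHEt3 and catalytic PdCl2[Ph2P(CH2)3PPh2] (THF, 0 °C), which delivers hydride to the sulfone-bearing carbon without moving the double bond, would return to 12.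

Further compounds
F1 | step 17 | 4-methoxy-3-methyl-5-[(2S,6E,10S)-13-(furan-3-yl)-2,6,10-trimethyl-10-(triethylsilyloxy)tridec-6-en-1-yl]furan-2(5H)-one | COC1=C(C)C(=O)OC1C[C@@H](C)CCC/C(C)=C/CC[C@@](C)(O[Si](CC)(CC)CC)CCCc1ccoc1
F2 | step 17 | 4-methoxy-3-methyl-5-(phenylselanyl)-5-[(2S,6E,10S)-13-(furan-3-yl)-2,6,10-trimethyl-10-(triethylsilyloxy)tridec-6-en-1-yl]furan-2(5H)-one | COC1=C(C)C(=O)OC1(C[C@@H](C)CCC/C(C)=C/CC[C@@](C)(O[Si](CC)(CC)CC)CCCc1ccoc1)[Se]c1ccccc1
F3 | step 17 | (5Z)-5-[(2S,6E,10S)-13-(furan-3-yl)-2,6,10-trimethyl-10-(triethylsilyloxy)tridec-6-en-1-ylidene]-4-methoxy-3-methylfuran-2(5H)-one | CC1=C(OC)/C(=C/[C@@H](C)CCC/C(C)=C/CC[C@@](C)(O[Si](CC)(CC)CC)CCCc2ccoc2)OC1=O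
F4 | step 16 | (3S,7E,11S)-1-chloro-14-(furan-3-yl)-3,7,11-trimethyl-11-(triethylsilyloxy)tetradec-7-en-1-yl 2-methyl-3-oxo-3-(phenylsulfanyl)propanoate | CC(C(=O)Sc1ccccc1)C(=O)OC(Cl)C[C@@H](C)CCC/C(C)=C/CC[C@@](C)(O[Si](CC)(CC)CC)CCCc1ccoc1
F5 | step 8 | {[(3R,6E)-3,7-dimethyl-8-(phenylsulfonyl)octa-1,6-dien-3-yl]oxy}triethylsilane | O=S(=O)(C/C(C)=C/CC[C@@](C)(O[Si](CC)(CC)CC)C=C)c1ccccc1
F6 | step 8 | (3S,7E,11R)-3,7,11-trimethyl-6-(phenylsulfonyl)-1,11-bis(triethylsilyloxy)trideca-7,12-diene | CC[Si](CC)(CC)OCC[C@@H](C)CCC(/C(C)=C/CC[C@@](C)(O[Si](CC)(CC)CC)C=C)S(=O)(=O)c1ccccc1
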